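**Plan**
- Retrosynthesis: C1–C7a and C3–C3a are cut together, which detaches ring A as a symmetric arylboronic acid and leaves an acyclic 1,2,4-triarylbut-3-yn-1-ol (alkyne = C1 and the benzylidene carbon, then C2, then C3–OH). C2–C3 is then cut to an axially chiral allenylboronate and O-benzylvanillin, and the allene is traced back to a propargylic carbinol from an aryl alkyne and 3,5-bis(benzyloxy)benzaldehyde.
- Forward: the four-carbon chain is joined first (alkynylation, SN2′ borylation, allenylboration). The only ring to be made, the five-membered ring, arises in step 6; global debenzylation ends the route.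
- Enabling feature: ring A is symmetric about its ipso carbon (C7a), so either ortho carbon (C3a) is ortho and para to the two ring oxygens (C4–O, C6–O) and is strongly nucleophilic. The alkyne is polarised by its guaiacyl ring, so ring A enters at C1 and H at the benzylidene carbon on the same side. The para-oxygenated guaiacyl ring on C3 stabilises a cation there.
- Stereochemistry: C2 comes from the R carbinol of a Ti/BINOL alkynylation, relayed centre → axis → centre (anti-SN2′, then cyclic SE2′). C3 is set trans to C2 in the ring closure; the E alkene comes from syn arylrhodation.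

Key step: step 6

Assumptions: indane numbering is used for the target (C1 = ring carbon of the benzylidene group, C2, C3, ring-fusion carbons C3a next to C3 and C7a next to C1; ring A = the fused dioxygenated benzene ring). Compounds 1, 3 and 10 are taken as commercially available. Step 5 is drawn for the anti carbinol; its epimer at the carbinol carbon would converge in step 6.

**Step 1**
Reactants: 1 4-(benzyloxy)-3-methoxybenzaldehyde
Product: 2 1-(benzyloxy)-4-ethynyl-2-methoxybenzene
Conditions: Ohira–Bestmann reagent, K2CO3, MeOH, 0 °C → rt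
Reagents that add atoms: dimethyl (1-diazo-2-oxopropyl)phosphonate, COP(=O)(OC)C(=[N+]=[N-])C(C)=O
Why: Seyferth–Gilbert homologation in its Ohira–Bestmann form converts an aryl aldehyde into the terminal alkyne under carbonate/methanol conditions that leave the benzyl and methyl ethers untouched; no stereocentre is formed.

**Step 2**
Reactants: 2 1-(benzyloxy)-4-ethynyl-2-methoxybenzene; 3 3,5-bis(benzyloxy)benzaldehyde
Product: 5 (R)-1-[3,5-bis(benzyloxy)phenyl]-3-[4-(benzyloxy)-3-methoxyphenyl]prop-2-yn-1-ol, via alkynyl(ethyl)zinc 4 (not isolated)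
Conditions: 2 (2 equiv), Et2Zn, PhMe, reflux; then (S)-BINOL (20 mol%), Ti(OiPr)4 (50 mol%), 3, CH2Cl2, rt; aqueous work-up
Reagents that add atoms: none
Why: Titanium–BINOL-catalysed enantioselective addition of an alkynylzinc reagent to an aromatic aldehyde, a substrate pairing this catalyst system handles well; (S)-BINOL is expected to deliver the alkynyl group to the Si face of 3 (the facial sense of the related dialkylzinc additions), which corresponds to the R carbinol that is later relayed to C2.

**Step 3**
Reactants: 5 (R)-1-[3,5-bis(benzyloxy)phenyl]-3-[4-(benzyloxy)-3-methoxyphenyl]prop-2-yn-1-ol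
Product: 6 (R)-1-[3,5-bis(benzyloxy)phenyl]-3-[4-(benzyloxy)-3-methoxyphenyl]prop-2-yn-1-yl methyl carbonate
Conditions: ClCO2Me, pyridine, DMAP (cat.), CH2Cl2, 0 °C
Reagents that add atoms: methyl chloroformate, COC(=O)Cl
Why: O-acylation of a secondary alcohol with a chloroformate does not touch the C–O bond of the stereocentre, so the R configuration is retained, and a carbonate is a sturdier leaving group than a sulfonate for this easily ionised diaryl propargylic system.

**Step 4**
Reactants: 6 (R)-1-[3,5-bis(benzyloxy)phenyl]-3-[4-(benzyloxy)-3-methoxyphenyl]prop-2-yn-1-yl methyl carbonate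
Product: 7 (M)-2-{3-[3,5-bis(benzyloxy)phenyl]-1-[4-(benzyloxy)-3-methoxyphenyl]propa-1,2-dien-1-yl}-4,4,5,5-tetramethyl-1,3,2-dioxaborolane
Conditions: Cu(OtBu) (10 mol%), Xantphos (10 mol%), B2pin2, THF, rt
Reagents that add atoms: bis(pinacolato)diboron, CC1(C)OB(OC1(C)C)B1OC(C)(C)C(C)(C)O1
Why: Copper-catalysed borylative SN2′ substitution of a propargylic carbonate: Cu–Bpin adds across the alkyne with boron on the carbon remote from the carbonate, and β-elimination of the carbonate anti to the new C–B bond gives the allene, so the R centre should be transferred to the M (Ra) axis.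

**Step 5**
Reactants: 7 (M)-2-{3-[3,5-bis(benzyloxy)phenyl]-1-[4-(benzyloxy)-3-methoxyphenyl]propa-1,2-dien-1-yl}-4,4,5,5-tetramethyl-1,3,2-dioxaborolane; 1 4-(benzyloxy)-3-methoxybenzaldehyde
Product: 9 (1S,2S)-1,4-bis[4-(benzyloxy)-3-methoxyphenyl]-2-[3,5-bis(benzyloxy)phenyl]but-3-yn-1-ol, via pinacol borate ester 8 (not isolated)
Conditions: PhMe, 60 °C; then aq. NaHCO3
Reagents that add atoms: none
Why: Allenylboration (propargylation) of an aldehyde through a closed six-membered transition state: boron binds the carbonyl oxygen and the C2–C3 bond forms at the allene terminus on the face that carries boron (syn SE2′), which converts the axis into the S centre at C2 and regenerates the alkyne; the anti carbinol should predominate, but its configuration is erased in step 6.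

**Step 6**
Reactants: 9 (1S,2S)-1,4-bis[4-(benzyloxy)-3-methoxyphenyl]-2-[3,5-bis(benzyloxy)phenyl]but-3-yn-1-ol; 10 [3,5-bis(benzyloxy)phenyl]boronic acid
Product: 12 hexa-O-benzylgnetulin, via E-alkenyl alcohol 11 (not isolated)
Conditions: 10 (1.5 equiv), [Rh(cod)OH]2 (3 mol%), dioxane/H2O 10:1, 70 °C; volatiles removed; then TFA (2 equiv), HFIP/CH2Cl2 1:4, 0.01 M, −20 → 0 °C, same flask
Reagents that add atoms: none
Why: In the first stage the aryl–rhodium species from 10 adds syn across the alkyne with ring A going to C1 and rhodium to the guaiacyl-bearing carbon (the alkenylrhodium α to an aryl ring is the favoured regioisomer), rhodium then migrates 1,4 to the ortho carbon C3a and is protonated, which fixes the E alkene of 11; in the second stage acid ionises the benzylic alcohol to a C3 cation stabilised by the para-oxygenated guaiacyl ring, and C3a, ortho and para to the two benzyloxy groups, captures it. The closest known reaction types are the rhodium-catalysed hydroarylation of aryl alkyl alkynes with arylboronic acids and the Friedel–Crafts cyclialkylation that closes 2,3-diarylindanes in resveratrol-oligomer chemistry; run in one flask they amount to a formal (3+2) annulation of the C7a–C3a edge of ring A onto C1–C2–C3. The five-membered ring closes by intramolecular electrophilic aromatic substitution, a 5-endo attack (endo with respect to the arene π bond) of C3a on the planar cation. The new stereocentre C3 is controlled by C2: the guaiacyl group takes the face of the forming ring opposite to the C2 aryl group, giving the trans-2,3-diaryl indane, so the carbinol configuration of 9 does not matter. The step needs regioselective aryl transfer to C1 (secured by the aryl/alkyl polarisation of the alkyne; the two ortho carbons of ring A are equivalent, so no second regiochemical question arises) and cyclisation through ring A and not through the guaiacyl ring on the alkene (secured by the far higher nucleophilicity of the 1,3-dioxygenated ring), without acid-induced migration of the exocyclic double bond (secured by low temperature, dilution and a weak acid in HFIP).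

**Step 7**
Reactants: 12 hexa-O-benzylgnetulin
Product: 13 gnetulin
Conditions: BCl3 (excess), pentamethylbenzene, CH2Cl2, −78 °C; then MeOH/H2O
Reagents that add atoms: none
Why: Lewis-acid debenzylation with BCl3 and pentamethylbenzene as a non-basic benzyl-cation scavenger cleaves aryl benzyl ethers selectively over aryl methyl ethers at −78 °C and, unlike hydrogenolysis, leaves the exocyclic stilbene double bond and both stereocentres untouched.

**Compound list**
1 | 4-(benzyloxy)-3-methoxybenzaldehyde (O-benzylvanillin) | O=Cc1ccc(OCc2ccccc2)c(OC)c1 | starting material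
2 | 1-(benzyloxy)-4-ethynyl-2-methoxybenzene | C#Cc1ccc(OCc2ccccc2)c(OC)c1 | intermediate
3 | 3,5-bis(benzyloxy)benzaldehyde | O=Cc1cc(OCc2ccccc2)cc(OCc2ccccc2)c1 | starting material
4 | ethyl{[4-(benzyloxy)-3-methoxyphenyl]ethynyl}zinc | CC[Zn]C#Cc1ccc(OCc2ccccc2)c(OC)c1 | intermediate
5 | (R)-1-[3,5-bis(benzyloxy)phenyl]-3-[4-(benzyloxy)-3-methoxyphenyl]prop-2-yn-1-ol | COc1cc(C#C[C@H](O)c2cc(OCc3ccccc3)cc(OCc3ccccc3)c2)ccc1OCc1ccccc1 | intermediate
6 | (R)-1-[3,5-bis(benzyloxy)phenyl]-3-[4-(benzyloxy)-3-methoxyphenyl]prop-2-yn-1-yl methyl carbonate | COc1cc(C#C[C@H](OC(=O)OC)c2cc(OCc3ccccc3)cc(OCc3ccccc3)c2)ccc1OCc1ccccc1 | intermediate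
7 | (M)-2-{3-[3,5-bis(benzyloxy)phenyl]-1-[4-(benzyloxy)-3-methoxyphenyl]propa-1,2-dien-1-yl}-4,4,5,5-tetramethyl-1,3,2-dioxaborolane (allenylboronate, Ra axis) | [H]C(c1cc(OCc2ccccc2)cc(OCc2ccccc2)c1)=[C@]=C(c1ccc(OCc2ccccc2)c(OC)c1)B1OC(C)(C)C(C)(C)O1 | intermediate
8 | 2-{[(1S,2S)-1,4-bis[4-(benzyloxy)-3-methoxyphenyl]-2-[3,5-bis(benzyloxy)phenyl]but-3-yn-1-yl]oxy}-4,4,5,5-tetramethyl-1,3,2-dioxaborolane | COc1cc(C#C[C@@H]([C@H](OB2OC(C)(C)C(C)(C)O2)c2ccc(OCc3ccccc3)c(OC)c2)c2cc(OCc3ccccc3)cc(OCc3ccccc3)c2)ccc1OCc1ccccc1 | intermediate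
9 | (1S,2S)-1,4-bis[4-(benzyloxy)-3-methoxyphenyl]-2-[3,5-bis(benzyloxy)phenyl]but-3-yn-1-ol | COc1cc(C#C[C@@H]([C@H](O)c2ccc(OCc3ccccc3)c(OC)c2)c2cc(OCc3ccccc3)cc(OCc3ccccc3)c2)ccc1OCc1ccccc1 | intermediate
10 | [3,5-bis(benzyloxy)phenyl]boronic acid | OB(O)c1cc(OCc2ccccc2)cc(OCc2ccccc2)c1 | starting material
11 | (1S,2S,3E)-1,4-bis[4-(benzyloxy)-3-methoxyphenyl]-2,3-bis[3,5-bis(benzyloxy)phenyl]but-3-en-1-ol | COc1cc(/C=C(\[C@@H]([C@H](O)c2ccc(OCc3ccccc3)c(OC)c2)c2cc(OCc3ccccc3)cc(OCc3ccccc3)c2)c2cc(OCc3ccccc3)cc(OCc3ccccc3)c2)ccc1OCc1ccccc1 | intermediate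
12 | hexa-O-benzylgnetulin, (1E,2S,3S)-4,6-bis(benzyloxy)-2-[3,5-bis(benzyloxy)phenyl]-1-[4-(benzyloxy)-3-methoxybenzylidene]-3-[4-(benzyloxy)-3-methoxyphenyl]indane | COc1cc(/C=C2/c3cc(OCc4ccccc4)cc(OCc4ccccc4)c3[C@H](c3ccc(OCc4ccccc4)c(OC)c3)[C@H]2c2cc(OCc3ccccc3)cc(OCc3ccccc3)c2)ccc1OCc1ccccc1 | intermediate
13 | gnetulin, (1E,2S,3S)-2-(3,5-dihydroxyphenyl)-1-(4-hydroxy-3-methoxybenzylidene)-3-(4-hydroxy-3-methoxyphenyl)indane-4,6-diol | COc1cc(/C=C2/c3cc(O)cc(O)c3[C@H](c3ccc(O)c(OC)c3)[C@H]2c2cc(O)cc(O)c2)ccc1O | target

**Step count and risks**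
Total steps: 7. Longest linear sequence: 7 steps (1 → 2 → 5 → 6 → 7 → 9 → 12 → 13).

Step 6 is the most likely to fail. Aryl transfer could go to the wrong alkyne carbon, because the C1 side is a hindered secondary carbon and the free hydroxyl group could steer rhodium to C1. In the acid stage, ring closure could take place through the guaiacyl ring, or the exocyclic double bond could migrate into the ring. The fallback fixes the regiochemistry with a silicon tether and separates the two stages. It sets out from 9: 1,1,3,3-tetramethyldisilazane (neat, 60 °C) should give the dimethylsilyl ether F1. Intramolecular syn hydrosilylation catalysed by Pt2(dvds)3 (dvds = 1,3-divinyl-1,1,3,3-tetramethyldisiloxane), a 5-exo-dig closure, should give the (E)-3-benzylidene-2,2-dimethyl-1,2-oxasilolane F2, with silicon on C1 and hydrogen cis to it. Hiyama–Denmark coupling of F2 with 1-iodo-3,5-bis(benzyloxy)benzene (Pd(dba)2, Bu4NF, THF) replaces silicon by ring A with retention of the double-bond geometry and frees the hydroxyl group. This is compound 11, where the fallback comes back to the route; 11 is then isolated and closed to 12 with the mildest acid that ionises it (catalytic TsOH in HFIP at −20 °C).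

Step 4 is next. The aryl group and the carbonate direct copper to different alkyne carbons, so regiocontrol in the Cu–Bpin addition may be lost, and the centre-to-axis transfer may erode. A sluggish addition of the hindered pinacol boronate in step 5 would call for the same remedy. The fallback is a palladium/zinc reductive propargylation that sets out from 5: MsCl, Et3N, CH2Cl2 at −78 °C should give the mesylate F3, used crude. Pd(OAc)2/PPh3 (cat.) and Et2Zn in THF at −20 °C in the presence of 1 then give, by anti oxidative addition of zerovalent palladium and transmetalation, the allenyl(ethyl)zinc species F4. F4 adds to 1 through a cyclic transition state with the same sense of centre → axis → centre transfer and comes back to the route at 9.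

Step 2 is third. Face selection in the alkynylzinc addition may be insufficient with this electron-rich alkyne. The fallback is a resolution that sets out from 2 and 3: the lithium acetylide of 2 (n-BuLi, THF, −78 °C) adds to 3 to give the racemic carbinol F5. Esterification with (S)-2-methoxy-2-phenylacetic acid (DCC, DMAP) gives two diastereomeric esters, the ester of the R carbinol F6 and the ester of the S carbinol F7, which are separated by chromatography or crystallisation. Methanolysis of F6 (K2CO3, MeOH) comes back to the route at 5.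

**Further compounds**
F1 | step 6 | dimethylsilyl ether of 9, {[(1S,2S)-1,4-bis[4-(benzyloxy)-3-methoxyphenyl]-2-[3,5-bis(benzyloxy)phenyl]but-3-yn-1-yl]oxy}dimethylsilane | COc1cc(C#C[C@@H]([C@H](O[SiH](C)C)c2ccc(OCc3ccccc3)c(OC)c2)c2cc(OCc3ccccc3)cc(OCc3ccccc3)c2)ccc1OCc1ccccc1
F2 | step 6 | (E)-3-[4-(benzyloxy)-3-methoxybenzylidene]-4-[3,5-bis(benzyloxy)phenyl]-5-[4-(benzyloxy)-3-methoxyphenyl]-2,2-dimethyl-1,2-oxasilolane (C4 and C5 configured as in 9) | COc1cc(/C=C2\[C@@H]([C@H](O[Si]2(C)C)c2ccc(OCc3ccccc3)c(OC)c2)c2cc(OCc3ccccc3)cc(OCc3ccccc3)c2)ccc1OCc1ccccc1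
F3 | step 4 | (R)-1-[3,5-bis(benzyloxy)phenyl]-3-[4-(benzyloxy)-3-methoxyphenyl]prop-2-yn-1-yl methanesulfonate | COc1cc(C#C[C@H](OS(C)(=O)=O)c2cc(OCc3ccccc3)cc(OCc3ccccc3)c2)ccc1OCc1ccccc1
F4 | step 4 | (P)-{3-[3,5-bis(benzyloxy)phenyl]-1-[4-(benzyloxy)-3-methoxyphenyl]propa-1,2-dien-1-yl}(ethyl)zinc | [H]C(c1cc(OCc2ccccc2)cc(OCc2ccccc2)c1)=[C@]=C(c1ccc(OCc2ccccc2)c(OC)c1)[Zn]CC
F5 | step 2 | racemic 1-[3,5-bis(benzyloxy)phenyl]-3-[4-(benzyloxy)-3-methoxyphenyl]prop-2-yn-1-ol | COc1cc(C#CC(O)c2cc(OCc3ccccc3)cc(OCc3ccccc3)c2)ccc1OCc1ccccc1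
F6 | step 2 | (R)-1-[3,5-bis(benzyloxy)phenyl]-3-[4-(benzyloxy)-3-methoxyphenyl]prop-2-yn-1-yl (S)-2-methoxy-2-phenylacetate | COc1cc(C#C[C@H](OC(=O)[C@@H](OC)c2ccccc2)c2cc(OCc3ccccc3)cc(OCc3ccccc3)c2)ccc1OCc1ccccc1
F7 | step 2 | (S)-1-[3,5-bis(benzyloxy)phenyl]-3-[4-(benzyloxy)-3-methoxyphenyl]prop-2-yn-1-yl (S)-2-methoxy-2-phenylacetate | COc1cc(C#C[C@@H](OC(=O)[C@@H](OC)c2ccccc2)c2cc(OCc3ccccc3)cc(OCc3ccccc3)c2)ccc1OCc1ccccc1
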